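The route rests on removing C8 from ring D (ent-kaurane numbering). Both ring bonds of the quaternary β-keto-lactone carbon (C8–C15, C8–C14) are made at once by inserting the lactone α-carbon into a cyclobutanone. The precursor is a spiro bis-lactone (rings A, B, E) carrying a diazo group at C8 and, on C9, a silyloxy chain that ends in a 3-substituted, locally symmetric cyclobutanone. Lewis acid makes C8 add to C15=O, then C14 migrates with loss of N2. One operation turns the four-membered ring into cyclopentanone ring D, closes ring C and sets C8 and C13. It exploits C8 as the carbon between C7=O and C15=O and the CH2 pair C14/C16 flanking C13.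

Key step: step 18

Remark: ring A = C1–C5, C10; ring B = δ-lactone C7, C8, C9, C10, C20, O; ring C = C8, C9, C11–C14; ring D = C8, C14, C13, C16, C15; ring E = γ-lactone C4, C5, C6, O, C19; C17 = CH2OH; C18 = CH3. (3,3-Dimethoxycyclobutyl)methanol is taken as commercially available, and the enantiomeric purity from step 2 is expected to be raised by crystallisation of bis-lactone 14.

Step 1
Reactants: 1 cyclohexanone
Product: 3 rac-allyl 1-methyl-2-oxocyclohexane-1-carboxylate, via allyl 2-oxocyclohexane-1-carboxylate 2 (not isolated)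
Conditions: NaH, diallyl carbonate, THF, 40 °C; then MeI, 23 °C
Reagents that add atoms: diallyl carbonate C=CCOC(=O)OCC=C; iodomethane CI
Why: Claisen-type C-acylation of the sodium enolate gives the stabilised β-keto ester enolate, which is C-methylated in the same flask; the racemic quaternary carbon is erased and reset in step 2.

Step 2
Reactants: 3 rac-allyl 1-methyl-2-oxocyclohexane-1-carboxylate
Product: 4 (S)-2-allyl-2-methylcyclohexan-1-one
Conditions: Pd2(dba)3 (cat.), (S)-t-BuPHOX (cat.), THF, 25 °C
Reagents that add atoms: none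
Why: In this decarboxylative asymmetric allylic alkylation (Tsuji allylation), zerovalent palladium ionises the allyl ester, CO2 is lost and the prochiral enolate is allylated in the chiral pocket, the (S)-ligand being the one known to give the (S)-ketone, which sets C4.

Step 3
Reactants: 4 (S)-2-allyl-2-methylcyclohexan-1-one
Product: 5 (S)-6-allyl-6-methylcyclohex-1-en-1-yl trifluoromethanesulfonate
Conditions: LiN(i-Pr)2, THF, −78 °C; PhNTf2, −78 → 0 °C
Reagents that add atoms: N-phenylbis(trifluoromethanesulfonimide) FC(F)(F)S(=O)(=O)N(c1ccccc1)S(=O)(=O)C(F)(F)F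
Why: Only C10 carries α-hydrogens, so enolisation and O-sulfonylation (enol triflate formation) can give one regioisomer only.

Step 4
Reactants: 5 (S)-6-allyl-6-methylcyclohex-1-en-1-yl trifluoromethanesulfonate
Product: 6 (S)-6-methyl-6-[(E)-prop-1-en-1-yl]cyclohex-1-en-1-yl trifluoromethanesulfonate
Conditions: RuHCl(CO)(PPh3)3 (cat.), toluene, 100 °C
Reagents that add atoms: none
Why: Ruthenium hydride olefin isomerisation (insertion/β-hydride elimination) moves the terminal alkene by one position to the more stable (E)-propenyl group and must stop at quaternary C4.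

Step 5
Reactants: 6 (S)-6-methyl-6-[(E)-prop-1-en-1-yl]cyclohex-1-en-1-yl trifluoromethanesulfonate
Product: 7 (S)-6-(hydroxymethyl)-6-methylcyclohex-1-en-1-yl trifluoromethanesulfonate
Conditions: O3, CH2Cl2–MeOH, −78 °C; NaBH4, −78 → 0 °C
Reagents that add atoms: ozone [O-][O+]=O
Why: Ozonolysis should pick the electron-rich propenyl alkene over the electron-poor enol triflate, and borohydride reduction of the ozonide gives the neopentyl alcohol C19–OH.

Step 6
Reactants: 7 (S)-6-(hydroxymethyl)-6-methylcyclohex-1-en-1-yl trifluoromethanesulfonate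
Product: 8 (R)-3a-methyl-3a,4,5,6-tetrahydro-2-benzofuran-1(3H)-one (rings A/E with C5=C10)
Conditions: Pd(PPh3)4 (cat.), CO (1 atm), Et3N, LiCl, MeCN, 65 °C
Reagents that add atoms: carbon monoxide [C-]#[O+]
Why: In this carbonylative lactonisation, oxidative addition of the enol triflate to zerovalent palladium, CO insertion and capture of the acyl palladium by the neighbouring hydroxyl install C6 and close ring E.

Step 7
Reactants: 8 (R)-3a-methyl-3a,4,5,6-tetrahydro-2-benzofuran-1(3H)-one
Product: 10 (3aR,7R,7aS)-7-ethenyl-3a-methylhexahydro-2-benzofuran-1(3H)-one (cis-fused; vinyl on C10 anti to CH3-18), via trimethylsilyl ketene acetal 9 (not isolated)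
Conditions: CH2=CHMgBr, CuBr·SMe2 (cat.), Me3SiCl, THF, −78 → −30 °C; 1 M HCl
Reagents that add atoms: vinylmagnesium bromide C=C[Mg]Br
Why: In this copper-catalysed, silyl-accelerated 1,4-addition the vinyl group should enter C10 anti to the angular methyl, and protonation of 9 at C5 should give the more stable cis ring fusion (H5 cis to CH3-18); C10 is planarised again in step 9.

Step 8
Reactants: 10 C10-vinyl lactone
Product: 11 C10-formyl lactone (4R,5S,10S): cis-fused rings A/E bearing CHO (C20) at C10
Conditions: O3, CH2Cl2, −78 °C; PPh3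
Reagents that add atoms: ozone [O-][O+]=O
Why: Ozonolysis with reductive work-up cleaves the only alkene to the aldehyde, whose carbon becomes C20.

Step 9
Reactants: 11 C10-formyl lactone
Product: 12 quaternary aldehyde ester (4R,5R,10R): C10 bears CHO (C20, cis to C6 and C19) and CH2CH2CO2Me (C9–C8–C7, cis to H5)
Conditions: methyl acrylate, DBU (cat.), MeCN, 40 °C
Reagents that add atoms: methyl acrylate C=CC(=O)OC
Why: In this Michael addition of the α-branched aldehyde enolate the acceptor should approach C10 equatorially, anti to the vicinal C5–C6 bond and away from axial C19, so C9 ends on the face of H5 and C10 is set.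

Step 10
Reactants: 12 quaternary aldehyde ester
Product: 14 spiro bis-lactone (4R,5R,10R) comprising rings A/B/E, via hydroxy ester 13 (not isolated)
Conditions: NaBH4, MeOH, 0 °C; then p-TsOH (cat.), toluene, 60 °C
Reagents that add atoms: none
Why: Chemoselective borohydride reduction of the aldehyde followed by acid-catalysed lactonisation of the δ-hydroxy ester closes ring B, and loss of methanol makes the bis-lactone the sink of any acyl migration.

Step 11
Reactants: 14 spiro bis-lactone
Product: 16 C8=C9 unsaturated spiro bis-lactone (4R,5R,10R), via α-phenylselanyl lactone 15 (not isolated)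
Conditions: LiN(SiMe3)2, THF, −78 °C; PhSeBr; then 30 % H2O2, pyridine, CH2Cl2, 0 → 23 °C
Reagents that add atoms: none
Why: Selenoxide syn-elimination works here because C8 is enolised in preference to C5, which lies between two quaternary carbons, and only the δ-lactone owns β-hydrogens.

Step 12
Reactants: 16 C8=C9 unsaturated spiro bis-lactone
Product: 18 C9-vinyl bis-lactone (4R,5R,9S,10R) with the vinyl group anti to C5, via trimethylsilyl ketene acetal 17 (not isolated)
Conditions: CH2=CHMgBr, CuBr·SMe2 (cat.), Me3SiCl, THF, −78 → −30 °C; 1 M HCl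
Reagents that add atoms: vinylmagnesium bromide C=C[Mg]Br
Why: In this copper-catalysed 1,4-addition, attack on C9 anti to the larger C10 substituent (C5, pseudo-axial in the reacting half-chair) should set C9, as with 4,4-disubstituted cyclohexenones.

Step 13
Reactants: 18 C9-vinyl bis-lactone
Product: 19 C9-formyl bis-lactone (4R,5R,9R,10R), CHO = C11
Conditions: O3, CH2Cl2, −78 °C; PPh3
Reagents that add atoms: ozone [O-][O+]=O
Why: Ozonolysis with neutral reductive work-up gives the C11 aldehyde without basic conditions that could epimerise C9.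

Step 14
Reactants: 20 (3,3-dimethoxycyclobutyl)methanol
Product: 21 3-(iodomethyl)-1,1-dimethoxycyclobutane
Conditions: I2, PPh3, imidazole, CH2Cl2, 0 → 23 °C
Reagents that add atoms: iodine II
Why: Appel-type iodination of the primary alcohol proceeds under buffered conditions that leave the ketal intact.

Step 15
Reactants: 19 C9-formyl bis-lactone; 21 3-(iodomethyl)-1,1-dimethoxycyclobutane
Product: 24 C11 silyl ether ketal (4R,5R,9R,10R,11R), via Grignard reagent 22 (not isolated), via secondary alcohol 23 (not isolated)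
Conditions: 21, Mg, Et2O, 23 °C; 19, THF, −78 °C; then TBSOTf, 2,6-lutidine, −78 → 0 °C
Reagents that add atoms: tert-butyldimethylsilyl triflate CC(C)(C)[Si](C)(C)OS(=O)(=O)C(F)(F)F
Why: Grignard addition to the aldehyde under Felkin–Anh control (quaternary C10 as the large group anti to the nucleophile) should set 11R, and silylating the magnesium alkoxide in the same flask forestalls acyl migration from O20 to O11.

Step 16
Reactants: 24 C11 silyl ether ketal
Product: 26 C8-hydroxymethylene lactone cyclobutanone (4R,5R,9S,10R,11R), via hydroxymethylene ketal 25 (not isolated)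
Conditions: LiN(SiMe3)2, THF, −78 °C; HCO2CH2CF3; AcOH; then PPTS, acetone–H2O, 45 °C
Reagents that add atoms: 2,2,2-trifluoroethyl formate O=COCC(F)(F)F; water O
Why: Claisen formylation of the δ-lactone enolate acidifies C8 while the ketone is still masked, and mild ketal hydrolysis then frees the cyclobutanone without touching the hindered silyl ether.

Step 17
Reactants: 26 C8-hydroxymethylene lactone cyclobutanone
Product: 27 α-diazo δ-lactone cyclobutanone (4R,5R,9S,10R,11R)
Conditions: 4-acetamidobenzenesulfonyl azide, Et3N, MeCN, 0 → 23 °C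
Reagents that add atoms: 4-acetamidobenzenesulfonyl azide CC(=O)Nc1ccc(cc1)S(=O)(=O)N=[N+]=[N-]
Why: In this Regitz deformylative diazo transfer the formyl group leaves on the sulfonamide, and Et3N is too weak to enolise the cyclobutanone or C5, so only C8 reacts.

Step 18
Reactants: 27 α-diazo δ-lactone cyclobutanone
Product: 29 pentacyclic β-keto lactone (4R,5R,8S,9S,10R,11R,13S) with rings A–E complete (C16 = CH2; 11-OTBS), via diazonium alkoxide 28 (not isolated)
Conditions: Sc(OTf)3 (10 mol %), 2,6-di-tert-butylpyridine, 4 Å MS, CH2Cl2 (0.005 M), −20 → 23 °C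
Reagents that add atoms: none
Why: Proposed new method: Sc(OTf)3 activates the strained C15 ketone, the nucleophilic diazo carbon C8 adds to it from the lactone face that carries the C9 side chain (7-exo-trig, giving bridged 28), and the cyclobutane bond C15–C14 that lies antiperiplanar to C8–N2+ migrates to C8 with loss of N2, so the four-membered ring becomes cyclopentanone ring D while the seven-membered ring shrinks to ring C. The closest known reaction type is the Lewis-acid-promoted Tiffeneau–Demjanov-type (Büchner–Curtius–Schlotterbeck) homologation of cyclobutanones and cyclohexanones with α-alkyl-α-diazo esters, known between separate partners and, for diazoalkanes, within one molecule; new is the tethered α-diazo lactone that delivers a bridged bicyclo[3.2.1]octane. C8 is controlled by C9, since addition cis to C11 followed by inversion at the migration terminus places C14 cis to C11 and C15 cis to H9, and C13, not stereogenic in 27, is fixed because only one of the two diastereotopic CH2 groups can stand antiperiplanar to the leaving group. In 28 the tether holds C15–O gauche to C8–N2+, which should suppress epoxide formation, and strain release favours carbon over hydride migration. The step needs attack on the ketone to outrun protonation of C8 (which would end in the C8=C9 lactone) and oligomerisation, hence sieves, a hindered pyridine and high dilution; lactones and silyl ether are inert.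

Step 19
Reactants: 29 pentacyclic β-keto lactone
Product: 30 16-methylene ketone (C16=C17 conjugated to C15=O; 4R,5R,8S,9S,10R,11R,13S)
Conditions: (CH2O)n, i-Pr2NH·CF3CO2H, THF, 65 °C
Reagents that add atoms: formaldehyde C=O
Why: Mannich-type α-methylenation can occur only at C16, the single enolisable position of the C15 ketone, and brings in C17.

Step 20
Reactants: 30 16-methylene ketone
Product: 32 11-O-TBS ether of the target (16S; CH2OH endo), via pinacol boronate 31 (not isolated)
Conditions: B2pin2, CuCl (cat.), Xantphos (cat.), NaOt-Bu (cat.), MeOH, THF, 23 °C; then 30 % H2O2, pH 7 phosphate buffer, 0 °C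
Reagents that add atoms: hydrogen peroxide OO
Why: In this copper-catalysed conjugate borylation boron adds to C17 and methanol should protonate the enolate at C16 from the open exo face (side of C14), leaving C17 endo, and neutral oxidation of the C–B bond gives the β-hydroxy ketone without epimerisation.

Step 21
Reactants: 32 11-O-TBS ether of the target
Product: 33 CNP0555433.1 (4R,5R,8S,9S,10R,11R,13S,16S)
Conditions: HF·pyridine, THF, 0 → 23 °C
Reagents that add atoms: none
Why: Fluoride desilylation in a weakly acidic medium frees 11-OH while avoiding the retro-aldol and β-elimination pathways that base would open for the C16 hydroxymethyl ketone.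

Compound list
1 | cyclohexanone | O=C1CCCCC1 | starting material
2 | allyl 2-oxocyclohexane-1-carboxylate | O=C1CCCCC1C(=O)OCC=C | intermediate
3 | rac-allyl 1-methyl-2-oxocyclohexane-1-carboxylate | CC1(CCCCC1=O)C(=O)OCC=C | intermediate
4 | (S)-2-allyl-2-methylcyclohexan-1-one | C[C@@]1(CC=C)CCCCC1=O | intermediate
5 | (S)-6-allyl-6-methylcyclohex-1-en-1-yl triflate | C[C@@]1(CC=C)CCCC=C1OS(=O)(=O)C(F)(F)F | intermediate
6 | (S)-6-methyl-6-[(E)-prop-1-en-1-yl]cyclohex-1-en-1-yl triflate | C[C@@]1(/C=C/C)CCCC=C1OS(=O)(=O)C(F)(F)F | intermediate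
7 | (S)-6-(hydroxymethyl)-6-methylcyclohex-1-en-1-yl triflate | C[C@@]1(CO)CCCC=C1OS(=O)(=O)C(F)(F)F | intermediate
8 | (R)-3a-methyl-3a,4,5,6-tetrahydro-2-benzofuran-1(3H)-one | C[C@@]12CCCC=C1C(=O)OC2 | intermediate
9 | trimethylsilyl ketene acetal of 10 | C[C@@]12CCC[C@H](C=C)C1=C(O[Si](C)(C)C)OC2 | intermediate
10 | (3aR,7R,7aS)-7-ethenyl-3a-methylhexahydro-2-benzofuran-1(3H)-one | C[C@@]12CCC[C@H](C=C)[C@@H]1C(=O)OC2 | intermediate
11 | C10-formyl lactone (4R,5S,10S) | C[C@@]12CCC[C@H](C=O)[C@@H]1C(=O)OC2 | intermediate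
12 | quaternary aldehyde ester (4R,5R,10R) | C[C@@]12CCC[C@](CCC(=O)OC)(C=O)[C@@H]1C(=O)OC2 | intermediate
13 | hydroxy ester (4R,5R,10R) | C[C@@]12CCC[C@](CCC(=O)OC)(CO)[C@@H]1C(=O)OC2 | intermediate
14 | spiro bis-lactone (4R,5R,10R) | C[C@@]12CCC[C@]3(COC(=O)CC3)[C@@H]1C(=O)OC2 | intermediate
15 | α-phenylselanyl lactone (C8 epimers) | C[C@@]12CCC[C@]3(COC(=O)C([Se]c4ccccc4)C3)[C@@H]1C(=O)OC2 | intermediate
16 | C8=C9 unsaturated spiro bis-lactone (4R,5R,10R) | C[C@@]12CCC[C@]3(COC(=O)C=C3)[C@@H]1C(=O)OC2 | intermediate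
17 | trimethylsilyl ketene acetal of 18 | C[C@@]12CCC[C@]3(COC(O[Si](C)(C)C)=C[C@H]3C=C)[C@@H]1C(=O)OC2 | intermediate
18 | C9-vinyl bis-lactone (4R,5R,9S,10R) | C[C@@]12CCC[C@]3(COC(=O)C[C@H]3C=C)[C@@H]1C(=O)OC2 | intermediate
19 | C9-formyl bis-lactone (4R,5R,9R,10R) | C[C@@]12CCC[C@]3(COC(=O)C[C@H]3C=O)[C@@H]1C(=O)OC2 | intermediate
20 | (3,3-dimethoxycyclobutyl)methanol | OCC1CC(OC)(OC)C1 | starting material
21 | 3-(iodomethyl)-1,1-dimethoxycyclobutane | ICC1CC(OC)(OC)C1 | intermediate
22 | [(3,3-dimethoxycyclobutyl)methyl]magnesium iodide | I[Mg]CC1CC(OC)(OC)C1 | intermediate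
23 | secondary alcohol (4R,5R,9R,10R,11R) | C[C@@]12CCC[C@]3(COC(=O)C[C@H]3[C@H](O)CC4CC(OC)(OC)C4)[C@@H]1C(=O)OC2 | intermediate
24 | C11 silyl ether ketal (4R,5R,9R,10R,11R) | C[C@@]12CCC[C@]3(COC(=O)C[C@H]3[C@H](O[Si](C)(C)C(C)(C)C)CC4CC(OC)(OC)C4)[C@@H]1C(=O)OC2 | intermediate
25 | C8-hydroxymethylene lactone ketal | C[C@@]12CCC[C@]3(COC(=O)C(=CO)[C@H]3[C@H](O[Si](C)(C)C(C)(C)C)CC4CC(OC)(OC)C4)[C@@H]1C(=O)OC2 | intermediate
26 | C8-hydroxymethylene lactone cyclobutanone | C[C@@]12CCC[C@]3(COC(=O)C(=CO)[C@H]3[C@H](O[Si](C)(C)C(C)(C)C)CC4CC(=O)C4)[C@@H]1C(=O)OC2 | intermediate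
27 | α-diazo δ-lactone cyclobutanone | C[C@@]12CCC[C@]3(COC(=O)C(=[N+]=[N-])[C@H]3[C@H](O[Si](C)(C)C(C)(C)C)CC4CC(=O)C4)[C@@H]1C(=O)OC2 | intermediate
28 | bridged diazonium alkoxide (C15 cis to C11 on ring B) | C[C@@]12CCC[C@]3(COC(=O)[C@]4([N+]#N)[C@H]3[C@H](O[Si](C)(C)C(C)(C)C)CC5CC4([O-])C5)[C@@H]1C(=O)OC2 | intermediate
29 | pentacyclic β-keto lactone, 11-OTBS, C16 = CH2 | C[C@@]12CCC[C@]3(COC(=O)[C@@]45C[C@@H](C[C@@H](O[Si](C)(C)C(C)(C)C)[C@H]43)CC5=O)[C@@H]1C(=O)OC2 | intermediate
30 | 16-methylene ketone, 11-OTBS | C[C@@]12CCC[C@]3(COC(=O)[C@@]45C[C@@H](C[C@@H](O[Si](C)(C)C(C)(C)C)[C@H]43)C(=C)C5=O)[C@@H]1C(=O)OC2 | intermediate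
31 | C17 pinacol boronate (C17 endo), 11-OTBS | C[C@@]12CCC[C@]3(COC(=O)[C@@]45C[C@@H](C[C@@H](O[Si](C)(C)C(C)(C)C)[C@H]43)[C@@H](CB6OC(C)(C)C(C)(C)O6)C5=O)[C@@H]1C(=O)OC2 | intermediate
32 | 11-O-TBS ether of the target | C[C@@]12CCC[C@]3(COC(=O)[C@@]45C[C@@H](C[C@@H](O[Si](C)(C)C(C)(C)C)[C@H]43)[C@@H](CO)C5=O)[C@@H]1C(=O)OC2 | intermediate
33 | CNP0555433.1 | C[C@@]12CCC[C@]3(COC(=O)[C@@]45C[C@@H](C[C@@H](O)[C@H]43)[C@@H](CO)C5=O)[C@@H]1C(=O)OC2 | target

Total step count: 21. Longest linear sequence: 20 (steps 1–13 and 15–21).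

Steps most likely to fail

Step 18. Protonation of the diazo carbon followed by hydride shift, or a medium-ring addition too slow to compete with decomposition, may consume 27. The fallback sets out from 24 and comes back at 29, using separate known operations.
- Bromination of the lithium enolate (LiN(SiMe3)2, then CBr4, THF, −78 °C) would give the α-bromo lactone ketal F1.
- PPTS in wet acetone would unmask the bromo lactone cyclobutanone F2.
- SmI2 (THF, −78 °C) would form C8–C15 by an intramolecular Reformatsky reaction to the bridged cyclobutanol F3.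
- Alkoxyl-radical β-fragmentation (PhI(OAc)2, I2, visible light; Suárez conditions) would open the four-membered ring to the γ-iodo ketone F4.
- Cs2CO3 in MeCN would alkylate the β-keto lactone at C8 (5-exo-tet) to 29.

Ring D still grows out of the cyclobutane. The fragmentation is not expected to tell the two CH2 groups apart, so only the C13 epimer drawn can close.

Step 9. Slow addition of the hindered enolate, reversal of the Michael addition or poor facial selectivity at C10 may intervene. The fallback sets out from 11 and comes back at 14.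
- A Tsuji–Trost α-allylation through the enamine (allyl alcohol, Pd(PPh3)4, benzhydrylamine, diphenyl phosphate, toluene, 40 °C) would give the α-allyl aldehyde F5 under the same facial bias.
- NaBH4 would give the neopentyl alcohol F6.
- 9-BBN followed by NaBO3 would give the diol F7.
- TEMPO/PhI(OAc)2 would oxidise the unhindered C7 carbinol first, so that the lactol is carried on to bis-lactone 14.

Step 15. Ring opening of the cyclobutylmethyl organometallic while it forms, attack on a lactone, or acyl migration to O11 before silylation may erode the coupling. The fallback sets out from 19 and comes back at 24.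
- Hosomi–Sakurai allylation (allyltrimethylsilane, BF3·OEt2, CH2Cl2, −78 °C, same Felkin–Anh sense) would give the homoallylic alcohol F8.
- Silylation (TBSOTf, 2,6-lutidine) would give the silyl ether F9.
- [2+2] Cycloaddition with dichloroketene (Cl3CCOCl, Zn–Cu, Et2O) would give the dichlorocyclobutanone F10. Its C13 epimers do not matter, because Zn/AcOH dechlorination to the cyclobutanone F11 removes that stereocentre.
- HC(OMe)3, MeOH and PPTS would then return ketal 24.

Further compounds
F1 | step 18 | α-bromo lactone ketal | C[C@@]12CCC[C@]3(COC(=O)C(Br)[C@H]3[C@H](O[Si](C)(C)C(C)(C)C)CC4CC(OC)(OC)C4)[C@@H]1C(=O)OC2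
F2 | step 18 | bromo lactone cyclobutanone | C[C@@]12CCC[C@]3(COC(=O)C(Br)[C@H]3[C@H](O[Si](C)(C)C(C)(C)C)CC4CC(=O)C4)[C@@H]1C(=O)OC2
F3 | step 18 | bridged cyclobutanol | C[C@@]12CCC[C@]3(COC(=O)[C@@H]4[C@H]3[C@H](O[Si](C)(C)C(C)(C)C)CC5CC4(O)C5)[C@@H]1C(=O)OC2
F4 | step 18 | γ-iodo ketone | C[C@@]12CCC[C@]3(COC(=O)C4[C@H]3[C@H](O[Si](C)(C)C(C)(C)C)C[C@H](CI)CC4=O)[C@@H]1C(=O)OC2
F5 | step 9 | α-allyl aldehyde | C[C@@]12CCC[C@](CC=C)(C=O)[C@@H]1C(=O)OC2
F6 | step 9 | neopentyl alcohol | C[C@@]12CCC[C@](CC=C)(CO)[C@@H]1C(=O)OC2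
F7 | step 9 | diol | C[C@@]12CCC[C@](CCCO)(CO)[C@@H]1C(=O)OC2
F8 | step 15 | homoallylic alcohol | C[C@@]12CCC[C@]3(COC(=O)C[C@H]3[C@H](O)CC=C)[C@@H]1C(=O)OC2
F9 | step 15 | silyl ether | C[C@@]12CCC[C@]3(COC(=O)C[C@H]3[C@H](O[Si](C)(C)C(C)(C)C)CC=C)[C@@H]1C(=O)OC2
F10 | step 15 | dichlorocyclobutanone | C[C@@]12CCC[C@]3(COC(=O)C[C@H]3[C@H](O[Si](C)(C)C(C)(C)C)CC4CC(=O)C4(Cl)Cl)[C@@H]1C(=O)OC2
F11 | step 15 | cyclobutanone | C[C@@]12CCC[C@]3(COC(=O)C[C@H]3[C@H](O[Si](C)(C)C(C)(C)C)CC4CC(=O)C4)[C@@H]1C(=O)OC2
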